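**Retrosynthetic overview**

1. Target 21 ⇐ lactol 20 (aldehyde-to-acid oxidation) ⇐ ester 19 ⇐ alcohol 12 + side-chain acid 17 (acylation of the C3 hydroxyl; 17 comes from but-2-yn-1-ol).
2. Key disconnection: the C4–Cα bond, made by trivalent-titanium epoxide opening and 5-exo-dig radical cyclization of propargylic acetal 11. This one step fixes the all-cis C3–O / C4–C / C5–O triad and frees the C3 hydroxyl.
3. Epoxide 8 ⇐ allylic alcohol 7 (hydroxyl-directed epoxidation) ⇐ cyclobutene 6 (ring-opening metathesis with ethylene gives the cis vinyl / 2-propenyl pair).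
4. Cyclobutene 3 ⇐ 3-methylcyclohex-2-enone 1 + propargyl silyl ether 2 by enantioselective [2+2] photocycloaddition (sets C1 and C6).
5. Ring order: the six-membered ring is bought; cyclobutene (step 1, opened in step 4); epoxide (step 5, opened in step 7); tetrahydrofuran acetal (step 7, opened in steps 12–13).

Assumption: silane 2 (propargyl alcohol carrying its silyl protecting group) is bought as such; ring carbons are called C1–C6 in the order of the target SMILES (C1 quaternary, C3 acyloxy, C4 acrylic acid, C5 hydroxyl, C6 hydroxy-isopropenyl), and Cα is the acrylic carbon bonded to C4.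

**Step 1**
Reactants: 1 3-methylcyclohex-2-en-1-one; 2 tert-butyl(dimethyl)(prop-2-yn-1-yloxy)silane
Product: 3 (1R,6R)-8-({[tert-butyl(dimethyl)silyl]oxy}methyl)-6-methylbicyclo[4.2.0]oct-7-en-2-one
Conditions: hν (366 nm), AlBr3-activated prolinol-derived B-aryl oxazaborolidine (50 mol %, enantiomer chosen for the (1R,6R) product), 2 (5 equiv), CH2Cl2, −75 °C
Reagents that add atoms: none
Why: Proposed new method: the closest known reaction is the AlBr3/oxazaborolidine-catalysed enantioselective [2+2] photocycloaddition of this same enone with alkenes, and the racemic enone–alkyne photocycloaddition via a triplet 1,4-biradical is also known, so the Lewis-acid-bound enone excited at 366 nm should add the alkyne on its unshielded face to give the necessarily cis-fused cyclobutene (C1 and C6 set together, absolute sense from the catalyst), with the CH2OSi-bearing alkyne carbon expected to bond to the less hindered α-carbon rather than the methyl-bearing β-carbon.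

**Step 2**
Reactants: 3 (1R,6R)-8-({[tert-butyl(dimethyl)silyl]oxy}methyl)-6-methylbicyclo[4.2.0]oct-7-en-2-one
Product: 5 (1R,6R)-8-({[tert-butyl(dimethyl)silyl]oxy}methyl)-6-methylbicyclo[4.2.0]octa-3,7-dien-2-one, via lithium enolate 4 (not isolated)
Conditions: LiN(iPr)2, THF, −78 °C; then PhS(Cl)=NtBu, −78 °C
Reagents that add atoms: none
Why: Mukaiyama dehydrogenation, in which kinetic deprotonation goes to the CH2 side (an enolate toward the ring-fusion carbon would be a strained methylenecyclobutene), the enolate is sulfenylated and the adduct eliminates at low temperature to the enone without touching either stereocentre.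

**Step 3**
Reactants: 5 (1R,6R)-8-({[tert-butyl(dimethyl)silyl]oxy}methyl)-6-methylbicyclo[4.2.0]octa-3,7-dien-2-one
Product: 6 (1R,2R,6R)-8-({[tert-butyl(dimethyl)silyl]oxy}methyl)-6-methylbicyclo[4.2.0]octa-3,7-dien-2-ol
Conditions: NaBH4, CeCl3·7H2O, MeOH, −78 to 0 °C
Reagents that add atoms: none
Why: Luche 1,2-reduction, in which hydride attacks the flattened bicyclic enone from the convex face, anti to the substituted cyclobutene carbon next to the carbonyl, so the new C5 hydroxyl ends up cis to the four-membered ring.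

**Step 4**
Reactants: 6 (1R,2R,6R)-8-({[tert-butyl(dimethyl)silyl]oxy}methyl)-6-methylbicyclo[4.2.0]octa-3,7-dien-2-ol
Product: 7 (1R,5R,6R)-6-(3-{[tert-butyl(dimethyl)silyl]oxy}prop-1-en-2-yl)-5-ethenyl-5-methylcyclohex-2-en-1-ol
Conditions: second-generation Grubbs catalyst RuCl2(=CHPh)(H2IMes)(PCy3) (5 mol %), ethylene (1 atm), CH2Cl2, rt
Reagents that add atoms: ethylene C=C
Why: Ring-opening cross-metathesis (ethenolysis) driven by cyclobutene strain turns the two cyclobutene carbons into the vinyl group on C1 and the 2-propenyl group on C6, which stay cis because no stereocentre is touched, while the unstrained cyclohexene does not react.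

**Step 5**
Reactants: 7 (1R,5R,6R)-6-(3-{[tert-butyl(dimethyl)silyl]oxy}prop-1-en-2-yl)-5-ethenyl-5-methylcyclohex-2-en-1-ol
Product: 8 (1S,2S,3R,4R,6R)-3-(3-{[tert-butyl(dimethyl)silyl]oxy}prop-1-en-2-yl)-4-ethenyl-4-methyl-7-oxabicyclo[4.1.0]heptan-2-ol
Conditions: VO(acac)2 (3 mol %), tBuOOH, CH2Cl2, 0 °C to rt
Reagents that add atoms: tert-butyl hydroperoxide CC(C)(C)OO
Why: Hydroxyl-directed vanadium-catalysed epoxidation delivers oxygen to the allylic ring alkene on the face of the C5 hydroxyl (cis-epoxy alcohol, sets C3 and C4 oxygen cis to C5–O) much faster than to the homoallylic 1,1-disubstituted alkene or the vinyl group.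

**Step 6**
Reactants: 8 (1S,2S,3R,4R,6R)-3-(3-{[tert-butyl(dimethyl)silyl]oxy}prop-1-en-2-yl)-4-ethenyl-4-methyl-7-oxabicyclo[4.1.0]heptan-2-ol; 9 3,3-dimethoxyprop-1-yne
Product: 11 tert-butyl[(2-{(1R,2S,3R,4R,6R)-4-ethenyl-2-[(1-methoxyprop-2-yn-1-yl)oxy]-4-methyl-7-oxabicyclo[4.1.0]heptan-3-yl}prop-2-en-1-yl)oxy]dimethylsilane (both epimers at the acetal carbon), via 3-chloro-3-methoxyprop-1-yne 10 (not isolated)
Conditions: 9 (3 equiv), AcCl, ZnBr2 (1 mol %), CH2Cl2, 0 °C to rt; then 8, iPr2NEt, 0 °C to rt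
Reagents that add atoms: none
Why: O-alkylation of the hindered alcohol with an α-chloro ether made in the flask from the acetal and acetyl chloride runs under basic conditions, so the epoxide survives and no ring stereocentre changes (the new acetal centre is a mixture that is erased in step 12).

**Step 7**
Reactants: 11 tert-butyl[(2-{(1R,2S,3R,4R,6R)-4-ethenyl-2-[(1-methoxyprop-2-yn-1-yl)oxy]-4-methyl-7-oxabicyclo[4.1.0]heptan-3-yl}prop-2-en-1-yl)oxy]dimethylsilane
Product: 12 (3aR,4R,6R,7R,7aS)-7-(3-{[tert-butyl(dimethyl)silyl]oxy}prop-1-en-2-yl)-6-ethenyl-2-methoxy-6-methyl-3-methylideneoctahydro-1-benzofuran-4-ol (both C2 epimers)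
Conditions: Cp2TiCl2 (20 mol %), Mn dust, 2,4,6-collidine·HCl, THF, rt, slow addition of 11
Reagents that add atoms: none
Why: Nugent–RajanBabu reductive epoxide opening/radical cyclization, in which trivalent titanium (Cp2TiCl) cleaves the epoxide C–O bond next to the oxygenated carbon to give the C4 radical, which closes 5-exo-dig onto the tethered alkyne and can only do so cis to the C5–O tether, so C4 is set cis to both flanking oxygens, the epoxide oxygen is released as the C3 hydroxyl with its configuration intact, and the vinyl radical is reduced and protonated to the exocyclic methylene.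

**Step 8**
Reactants: 13 but-2-yn-1-ol
Product: 15 (2Z)-3-iodobut-2-en-1-ol, via alkenylaluminate 14 (not isolated)
Conditions: NaAlH2(OCH2CH2OMe)2, THF, 0 °C to rt; then I2, −78 °C
Reagents that add atoms: iodine II
Why: Hydroxyl-directed trans-hydroalumination of the propargylic alcohol places aluminium on C3 cis to the CH2O group, and iodinolysis with retention gives the Z vinyl iodide.

**Step 9**
Reactants: 15 (2Z)-3-iodobut-2-en-1-ol
Product: 16 (2Z)-3-iodobut-2-en-1-yl acetate
Conditions: Ac2O, pyridine, CH2Cl2, 0 °C to rt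
Reagents that add atoms: acetic anhydride CC(=O)OC(C)=O
Why: Simple O-acetylation of the primary alcohol, which leaves the alkene geometry unchanged.

**Step 10**
Reactants: 16 (2Z)-3-iodobut-2-en-1-yl acetate
Product: 17 (2Z)-4-(acetyloxy)-2-methylbut-2-enoic acid
Conditions: Pd(OAc)2 (3 mol %, no phosphine), CO (1 atm), H2O, Et3N, DMF, 40 °C
Reagents that add atoms: carbon monoxide [C-]#[O+]; water O
Why: Palladium-catalysed hydroxycarbonylation (oxidative addition to the vinyl iodide, CO insertion, hydrolysis of the acylpalladium) proceeds with retention of the Z geometry, and the phosphine-free catalyst under CO is a poor ionizer of the allylic acetate.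

**Step 11**
Reactants: 12 (3aR,4R,6R,7R,7aS)-7-(3-{[tert-butyl(dimethyl)silyl]oxy}prop-1-en-2-yl)-6-ethenyl-2-methoxy-6-methyl-3-methylideneoctahydro-1-benzofuran-4-ol; 17 (2Z)-4-(acetyloxy)-2-methylbut-2-enoic acid
Product: 19 (3aR,4R,6R,7R,7aS)-7-(3-{[tert-butyl(dimethyl)silyl]oxy}prop-1-en-2-yl)-6-ethenyl-2-methoxy-6-methyl-3-methylideneoctahydro-1-benzofuran-4-yl (2Z)-4-(acetyloxy)-2-methylbut-2-enoate, via mixed anhydride 18 (not isolated)
Conditions: 2,4,6-Cl3C6H2COCl, Et3N, toluene, rt; then 12, toluene, 80 °C, no DMAP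
Reagents that add atoms: none
Why: Yamaguchi esterification through the mixed anhydride acylates the equatorial C3 hydroxyl without touching a stereocentre, and omitting the nucleophilic catalyst (as is done for angelate esters) avoids Z-to-E isomerization and displacement of the allylic acetate.

**Step 12**
Reactants: 19 (3aR,4R,6R,7R,7aS)-7-(3-{[tert-butyl(dimethyl)silyl]oxy}prop-1-en-2-yl)-6-ethenyl-2-methoxy-6-methyl-3-methylideneoctahydro-1-benzofuran-4-yl (2Z)-4-(acetyloxy)-2-methylbut-2-enoate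
Product: 20 (3aR,4R,6R,7R,7aS)-6-ethenyl-2-hydroxy-7-(3-hydroxyprop-1-en-2-yl)-6-methyl-3-methylideneoctahydro-1-benzofuran-4-yl (2Z)-4-(acetyloxy)-2-methylbut-2-enoate (anomer mixture)
Conditions: HCl (1 M aq), THF, 0 °C to rt
Reagents that add atoms: water O
Why: Mild aqueous-acid hydrolysis cleaves the primary silyl ether and the conjugation-activated methyl acetal in one operation to give the lactol, while the enoate, the allylic acetate and all stereocentres are untouched.

**Step 13**
Reactants: 20 (3aR,4R,6R,7R,7aS)-6-ethenyl-2-hydroxy-7-(3-hydroxyprop-1-en-2-yl)-6-methyl-3-methylideneoctahydro-1-benzofuran-4-yl (2Z)-4-(acetyloxy)-2-methylbut-2-enoate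
Product: 21 2-[(1S,2S,3R,4R,6R)-6-{[(2Z)-4-(acetyloxy)-2-methylbut-2-enoyl]oxy}-4-ethenyl-2-hydroxy-3-(3-hydroxyprop-1-en-2-yl)-4-methylcyclohexyl]prop-2-enoic acid (CNP0261293.6)
Conditions: NaClO2, NaH2PO4, 2-methylbut-2-ene, tBuOH/H2O, 0 °C; cold work-up at pH 5
Reagents that add atoms: sodium chlorite [Na+].[O-]Cl=O
Why: Pinnick oxidation of the lactol through its open 2-substituted acrolein form gives the acrylic acid and frees the C5 hydroxyl without touching alcohols, alkenes, esters or stereocentres, and the buffered cold work-up limits relactonization.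

**Compound list**

1 | 3-methylcyclohex-2-en-1-one | CC1=CC(=O)CCC1 | starting material
2 | tert-butyl(dimethyl)(prop-2-yn-1-yloxy)silane | C#CCO[Si](C)(C)C(C)(C)C | starting material
3 | (1R,6R)-8-({[tert-butyl(dimethyl)silyl]oxy}methyl)-6-methylbicyclo[4.2.0]oct-7-en-2-one | C1=C(CO[Si](C)(C)C(C)(C)C)[C@@H]2C(=O)CCC[C@]12C | intermediate
4 | lithium enolate of 3 (enolate toward the ring CH2) | C1=C(CO[Si](C)(C)C(C)(C)C)[C@@H]2C(O[Li])=CCC[C@]12C | intermediate
5 | (1R,6R)-8-({[tert-butyl(dimethyl)silyl]oxy}methyl)-6-methylbicyclo[4.2.0]octa-3,7-dien-2-one | C1=C(CO[Si](C)(C)C(C)(C)C)[C@@H]2C(=O)C=CC[C@]12C | intermediate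
6 | (1R,2R,6R)-8-({[tert-butyl(dimethyl)silyl]oxy}methyl)-6-methylbicyclo[4.2.0]octa-3,7-dien-2-ol | C1=C(CO[Si](C)(C)C(C)(C)C)[C@@H]2[C@H](O)C=CC[C@]12C | intermediate
7 | (1R,5R,6R)-6-(3-{[tert-butyl(dimethyl)silyl]oxy}prop-1-en-2-yl)-5-ethenyl-5-methylcyclohex-2-en-1-ol | C=C[C@@]1(C)CC=C[C@@H](O)[C@H]1C(=C)CO[Si](C)(C)C(C)(C)C | intermediate
8 | (1S,2S,3R,4R,6R)-3-(3-{[tert-butyl(dimethyl)silyl]oxy}prop-1-en-2-yl)-4-ethenyl-4-methyl-7-oxabicyclo[4.1.0]heptan-2-ol | C=C[C@@]1(C)C[C@H]2O[C@H]2[C@@H](O)[C@H]1C(=C)CO[Si](C)(C)C(C)(C)C | intermediate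
9 | 3,3-dimethoxyprop-1-yne | C#CC(OC)OC | starting material
10 | 3-chloro-3-methoxyprop-1-yne (racemic) | C#CC(Cl)OC | intermediate
11 | tert-butyl[(2-{(1R,2S,3R,4R,6R)-4-ethenyl-2-[(1-methoxyprop-2-yn-1-yl)oxy]-4-methyl-7-oxabicyclo[4.1.0]heptan-3-yl}prop-2-en-1-yl)oxy]dimethylsilane, acetal epimers | C=C[C@@]1(C)C[C@H]2O[C@H]2[C@@H](OC(OC)C#C)[C@H]1C(=C)CO[Si](C)(C)C(C)(C)C | intermediate
12 | (3aR,4R,6R,7R,7aS)-7-(3-{[tert-butyl(dimethyl)silyl]oxy}prop-1-en-2-yl)-6-ethenyl-2-methoxy-6-methyl-3-methylideneoctahydro-1-benzofuran-4-ol, C2 epimers | C=C[C@@]1(C)C[C@@H](O)[C@H]2C(=C)C(OC)O[C@H]2[C@H]1C(=C)CO[Si](C)(C)C(C)(C)C | intermediate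
13 | but-2-yn-1-ol | CC#CCO | starting material
14 | sodium 2,2-bis(2-methoxyethoxy)-3-methyl-2,5-dihydro-1,2-oxaaluminol-2-uide | CC1=CCO[Al-]1(OCCOC)OCCOC.[Na+] | intermediate
15 | (2Z)-3-iodobut-2-en-1-ol | C/C(I)=C/CO | intermediate
16 | (2Z)-3-iodobut-2-en-1-yl acetate | C/C(I)=C/COC(C)=O | intermediate
17 | (2Z)-4-(acetyloxy)-2-methylbut-2-enoic acid | OC(=O)/C(C)=C\COC(C)=O | intermediate
18 | (2Z)-4-(acetyloxy)-2-methylbut-2-enoic 2,4,6-trichlorobenzoic anhydride | O=C(OC(=O)/C(C)=C\COC(C)=O)c1c(Cl)cc(Cl)cc1Cl | intermediate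
19 | (3aR,4R,6R,7R,7aS)-7-(3-{[tert-butyl(dimethyl)silyl]oxy}prop-1-en-2-yl)-6-ethenyl-2-methoxy-6-methyl-3-methylideneoctahydro-1-benzofuran-4-yl (2Z)-4-(acetyloxy)-2-methylbut-2-enoate, C2 epimers | C=C[C@@]1(C)C[C@@H](OC(=O)/C(C)=C\COC(C)=O)[C@H]2C(=C)C(OC)O[C@H]2[C@H]1C(=C)CO[Si](C)(C)C(C)(C)C | intermediate
20 | (3aR,4R,6R,7R,7aS)-6-ethenyl-2-hydroxy-7-(3-hydroxyprop-1-en-2-yl)-6-methyl-3-methylideneoctahydro-1-benzofuran-4-yl (2Z)-4-(acetyloxy)-2-methylbut-2-enoate, anomers | C=C[C@@]1(C)C[C@@H](OC(=O)/C(C)=C\COC(C)=O)[C@H]2C(=C)C(O)O[C@H]2[C@H]1C(=C)CO | intermediate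
21 | 2-[(1S,2S,3R,4R,6R)-6-{[(2Z)-4-(acetyloxy)-2-methylbut-2-enoyl]oxy}-4-ethenyl-2-hydroxy-3-(3-hydroxyprop-1-en-2-yl)-4-methylcyclohexyl]prop-2-enoic acid | C=C[C@@]1(C)C[C@@H](OC(=O)/C(C)=C\COC(C)=O)[C@@H](C(=C)C(=O)O)[C@@H](O)[C@H]1C(=C)CO | target

**Step count**

Total: 13 steps. Longest linear sequence: 10 steps (steps 1–7, 11, 12, 13); steps 8–10 make the side-chain acid.

**Three steps most likely to fail, with fallbacks**

Step 1 (the alkyne partner is untested under the chiral Lewis-acid conditions, and the regiochemistry of ring closure is uncertain). The fallback sets out from 1 and returns at 7, building the C1/C6 pair without a cyclobutene. Copper-catalysed asymmetric conjugate addition of a vinylalane (CH2=CHMgBr/Me2AlCl, Cu(OTf)2, chiral phosphoramidite) to 1 with TMSOTf trapping gives (R)-[(3-ethenyl-3-methylcyclohex-1-en-1-yl)oxy]trimethylsilane F1. Palladium-catalysed alkenylation of its tin enolate (Bu3SnF, PdCl2(P(o-tol)3)2, toluene, 85 °C) with (2-bromoprop-2-en-1-yl)oxy(tert-butyl)dimethylsilane gives (2R,3R)-2-(3-{[tert-butyl(dimethyl)silyl]oxy}prop-1-en-2-yl)-3-ethenyl-3-methylcyclohexan-1-one F2 after separation from its C6 epimer, which is recycled by base equilibration. Mukaiyama dehydrogenation as in step 2 gives (5R,6R)-6-(3-{[tert-butyl(dimethyl)silyl]oxy}prop-1-en-2-yl)-5-ethenyl-5-methylcyclohex-2-en-1-one F3, and Luche reduction then gives 7, with lower facial control than in the bicyclic series.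

Step 7 (the epoxide may open at the other carbon, or the C4 radical may be reduced by titanium and eliminate to the alkene before it cyclizes). The fallback sets out from 7 and returns at 12, reversing the roles so that the radical sits on the tether. Bromo-acetalization of 7 with methoxyallene and NBS (CH2Cl2, −78 °C) gives the 2-bromoallyl mixed acetal, the O-(2-bromo-1-methoxyprop-2-en-1-yl) ether of 7, F4. Bu3SnH/AIBN under air then effects vinyl-radical 5-exo-trig cyclization onto C4 (cis-fused by the tether) with oxygen capture at C3 and PPh3 work-up. This gives the C3-hydroxy bicyclic acetal as an epimer mixture at C3 (drawn as the C3 epimer of 12) F5. Dess–Martin oxidation gives the C3 ketone F6, and NaBH4/CeCl3 reduction from the convex face, anti to the C4–Cα bond, returns 12.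

Step 11 (a hindered alcohol without a nucleophilic catalyst, and an acid that can isomerize or lose acetate). The fallback sets out from 12 and 16 and returns at 19. Palladium-catalysed carbonylative esterification of 12 with vinyl iodide 16 (Pd(OAc)2, Xantphos, CO 1 atm, Et3N, toluene, 70 °C) forms the ester from an acylpalladium species, so neither the free acid nor an activated acyl donor is needed. It makes no compound outside the list (F0).

**Further compounds**

F1 | step 1 | (R)-[(3-ethenyl-3-methylcyclohex-1-en-1-yl)oxy]trimethylsilane | C=C[C@@]1(C)CCCC(O[Si](C)(C)C)=C1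
F2 | step 1 | (2R,3R)-2-(3-{[tert-butyl(dimethyl)silyl]oxy}prop-1-en-2-yl)-3-ethenyl-3-methylcyclohexan-1-one | C=C[C@@]1(C)CCCC(=O)[C@H]1C(=C)CO[Si](C)(C)C(C)(C)C
F3 | step 1 | (5R,6R)-6-(3-{[tert-butyl(dimethyl)silyl]oxy}prop-1-en-2-yl)-5-ethenyl-5-methylcyclohex-2-en-1-one | C=C[C@@]1(C)CC=CC(=O)[C@H]1C(=C)CO[Si](C)(C)C(C)(C)C
F4 | step 7 | O-(2-bromo-1-methoxyprop-2-en-1-yl) ether of 7 (acetal epimers) | C=C[C@@]1(C)CC=C[C@@H](OC(OC)C(Br)=C)[C@H]1C(=C)CO[Si](C)(C)C(C)(C)C
F5 | step 7 | C3 epimer of 12 (C3 hydroxyl trans to the C4–Cα bond; formed with some 12) | C=C[C@@]1(C)C[C@H](O)[C@H]2C(=C)C(OC)O[C@H]2[C@H]1C(=C)CO[Si](C)(C)C(C)(C)C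
F6 | step 7 | (3aS,6R,7R,7aS)-7-(3-{[tert-butyl(dimethyl)silyl]oxy}prop-1-en-2-yl)-6-ethenyl-2-methoxy-6-methyl-3-methylidenehexahydro-1-benzofuran-4(2H)-one | C=C[C@@]1(C)CC(=O)[C@H]2C(=C)C(OC)O[C@H]2[C@H]1C(=C)CO[Si](C)(C)C(C)(C)C
F0 | step 11 | none | none
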